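**Strategy.** Everything rests on cutting the anilide bond between the lactam nitrogen and arene carbon C20 (ring C16–C21). Acylating an aniline nitrogen that sits next to the C21 oxygen substituent is avoided: instead the unhindered primary amide at C1 of a (2Z,4Z)-dienamide is N-arylated intramolecularly by the C20 aryl iodide under copper catalysis, which forms N–C20 and closes the 19-membered ansa ring in one operation. The substrate is the complete open chain C1–C15 bearing all seven stereocentres and the three Z-alkenes, attached at C15 to a 3-iodo-2,5-dimethoxyphenyl ring, with the C7 hydroxyl as its tert-butyldimethylsilyl ether; iodide is chosen over bromide so that closure runs near 60 °C.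

Key step: step 28

Remark: the target is made exactly as drawn, (2Z,4Z,8Z) with 6S,7S,10S,11R,12S,14S,15R (C1 = lactam carbonyl); open-chain amide 41 and macrolactam 42 carry the same configurations, and no organolithium, palladium or nickel step follows the introduction of the aryl iodide.
Remark: alkoxides, N-anions and phosphonate carbanions formed by deprotonation are counted as part of the conditions; covalent intermediates that are not isolated are numbered.

Step 1
Reactants: 1 2-hydroxy-5-methoxybenzaldehyde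
Product: 2 2-hydroxy-3-iodo-5-methoxybenzaldehyde
Conditions: N-iodosuccinimide, TsOH·H2O (cat.), MeCN, rt
Reagents that add atoms: N-iodosuccinimide, O=C1CCC(=O)N1I
Why: Electrophilic aromatic iodination; the phenol directs to its only free ortho position, which is meta to the formyl group, whereas both positions next to the methoxy group are ortho or para to the deactivating aldehyde.

Step 2
Reactants: 2 2-hydroxy-3-iodo-5-methoxybenzaldehyde
Product: 3 3-iodo-2,5-dimethoxybenzaldehyde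
Conditions: MeI, K2CO3, DMF, rt
Reagents that add atoms: iodomethane, CI
Why: Williamson ether synthesis on the phenoxide.

Step 3
Reactants: 3 3-iodo-2,5-dimethoxybenzaldehyde
Product: 5 (1R,2S)-1-(3-iodo-2,5-dimethoxyphenyl)-2-methylbut-3-en-1-ol, via O-diisopinocampheylboryl ether 4 (not isolated)
Conditions: cis-2-butene, n-BuLi, KOt-Bu, THF, −78 to −45 °C; (+)-Ipc2BOMe [from (−)-α-pinene], −78 °C; BF3·OEt2; 3, −78 °C; then NaOH, H2O2
Reagents that add atoms: cis-2-butene, C/C=C\C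
Why: Brown asymmetric crotylboration; the (Z)-crotylborane reacts through a closed chair transition state to give the syn adduct, and the isopinocampheyl groups of this antipode direct the crotyl unit to the re face of the aldehyde, which sets C15 (R) and C14 (S).

Step 4
Reactants: 5 (1R,2S)-1-(3-iodo-2,5-dimethoxyphenyl)-2-methylbut-3-en-1-ol
Product: 6 1-iodo-2,5-dimethoxy-3-[(1R,2S)-1-methoxy-2-methylbut-3-en-1-yl]benzene
Conditions: NaH, MeI, THF/DMF, 0 °C to rt
Reagents that add atoms: iodomethane, CI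
Why: Williamson O-methylation of the secondary alkoxide, which touches no stereocentre.

Step 5
Reactants: 6 1-iodo-2,5-dimethoxy-3-[(1R,2S)-1-methoxy-2-methylbut-3-en-1-yl]benzene
Product: 8 (3S,4R)-4-(3-iodo-2,5-dimethoxyphenyl)-4-methoxy-3-methylbutan-1-ol, via B-alkyl-9-borabicyclo[3.3.1]nonane 7 (not isolated)
Conditions: 9-BBN, THF, 0 °C to rt; then NaOH, H2O2
Reagents that add atoms: hydrogen peroxide, OO
Why: Anti-Markovnikov hydroboration–oxidation of the monosubstituted alkene with a bulky dialkylborane gives the primary alcohol (C12) and leaves the aryl iodide alone.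

Step 6
Reactants: 8 (3S,4R)-4-(3-iodo-2,5-dimethoxyphenyl)-4-methoxy-3-methylbutan-1-ol
Product: 9 (3S,4R)-4-(3-iodo-2,5-dimethoxyphenyl)-4-methoxy-3-methylbutanal
Conditions: Dess–Martin periodinane, pyridine, CH2Cl2, rt
Reagents that add atoms: none
Why: Dess–Martin oxidation of a primary alcohol to the aldehyde under buffered, non-epimerising conditions.

Step 7
Reactants: 9 (3S,4R)-4-(3-iodo-2,5-dimethoxyphenyl)-4-methoxy-3-methylbutanal
Product: 11 (4R,6S,7R)-7-(3-iodo-2,5-dimethoxyphenyl)-7-methoxy-6-methylhept-1-en-4-ol, via O-diisopinocampheylboryl ether 10 (not isolated)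
Conditions: (+)-Ipc2BOMe, CH2=CHCH2MgBr, Et2O, 0 °C to rt; 9, −78 °C; then NaOH, H2O2
Reagents that add atoms: allylmagnesium bromide, C=CC[Mg]Br
Why: Brown asymmetric allylboration; the same borane antipode again delivers the allyl group to the re face under reagent control, setting C12 (descriptor R here, the arrangement that becomes 12S once C11 is oxidised), and it converts any minor enantiomer from step 3 into a separable diastereomer.

Step 8
Reactants: 11 (4R,6S,7R)-7-(3-iodo-2,5-dimethoxyphenyl)-7-methoxy-6-methylhept-1-en-4-ol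
Product: 12 1-[(1R,2S,4R)-1,4-dimethoxy-2-methylhept-6-en-1-yl]-3-iodo-2,5-dimethoxybenzene
Conditions: NaH, MeI, THF/DMF, 0 °C to rt
Reagents that add atoms: iodomethane, CI
Why: Williamson O-methylation installs the C12 methoxy group with retention.

Step 9
Reactants: 12 1-[(1R,2S,4R)-1,4-dimethoxy-2-methylhept-6-en-1-yl]-3-iodo-2,5-dimethoxybenzene
Product: 13 1-[(1R,2S,4S,5E)-1,4-dimethoxy-2-methylhept-5-en-1-yl]-3-iodo-2,5-dimethoxybenzene (mainly E)
Conditions: second-generation Grubbs catalyst (5 mol%), MeOH, 60 °C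
Reagents that add atoms: none
Why: Ruthenium hydride-catalysed alkene isomerisation (the hydride arises from the carbene complex in hot methanol) moves the terminal double bond by one position to the propenyl ether, and further migration is slow because it would need insertion at the hindered methoxy-bearing carbon.

Step 10
Reactants: 13 1-[(1R,2S,4S,5E)-1,4-dimethoxy-2-methylhept-5-en-1-yl]-3-iodo-2,5-dimethoxybenzene
Product: 15 (2S,4S,5R)-5-(3-iodo-2,5-dimethoxyphenyl)-2,5-dimethoxy-4-methylpentanal, via vicinal diol 14 (not isolated)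
Conditions: OsO4 (cat.), NaIO4, 2,6-lutidine, dioxane/H2O, rt
Reagents that add atoms: osmium tetroxide, O=[Os](=O)(=O)=O; sodium periodate, [Na+].[O-]I(=O)(=O)=O
Why: Lemieux–Johnson oxidative cleavage (dihydroxylation, then periodate glycol cleavage) gives the α-methoxy aldehyde without ozone, which spares the electron-rich arene; the aldehyde is used crude.

Step 11
Reactants: 15 (2S,4S,5R)-5-(3-iodo-2,5-dimethoxyphenyl)-2,5-dimethoxy-4-methylpentanal
Product: 17 (3S,4R,5S,7S,8R)-8-(3-iodo-2,5-dimethoxyphenyl)-5,8-dimethoxy-3,7-dimethyloct-1-en-4-ol, via O-diisopinocampheylboryl ether 16 (not isolated)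
Conditions: cis-2-butene, n-BuLi, KOt-Bu, THF, −78 to −45 °C; (+)-Ipc2BOMe, −78 °C; BF3·OEt2; 15, −78 °C; then NaOH, H2O2
Reagents that add atoms: cis-2-butene, C/C=C\C
Why: Brown asymmetric (Z)-crotylboration; the chair transition state gives the 10,11-syn relationship, re-face delivery by the borane sets C11 (R) and C10 (S), and this sense coincides with Felkin addition anti to the α-methoxy group, so reagent and substrate control are matched for the 11,12-anti product.

Step 12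
Reactants: 17 (3S,4R,5S,7S,8R)-8-(3-iodo-2,5-dimethoxyphenyl)-5,8-dimethoxy-3,7-dimethyloct-1-en-4-ol
Product: 18 1-iodo-2,5-dimethoxy-3-[(1R,2S,4S,5R,6S)-1,4,5-trimethoxy-2,6-dimethyloct-7-en-1-yl]benzene
Conditions: NaH, MeI, THF/DMF, 0 °C to rt
Reagents that add atoms: iodomethane, CI
Why: Williamson O-methylation installs the C11 methoxy group with retention.

Step 13
Reactants: 18 1-iodo-2,5-dimethoxy-3-[(1R,2S,4S,5R,6S)-1,4,5-trimethoxy-2,6-dimethyloct-7-en-1-yl]benzene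
Product: 20 (2R,3R,4S,6S,7R)-7-(3-iodo-2,5-dimethoxyphenyl)-3,4,7-trimethoxy-2,6-dimethylheptanal, via vicinal diol 19 (not isolated)
Conditions: OsO4 (cat.), NaIO4, 2,6-lutidine, dioxane/H2O, rt
Reagents that add atoms: osmium tetroxide, O=[Os](=O)(=O)=O; sodium periodate, [Na+].[O-]I(=O)(=O)=O
Why: Lemieux–Johnson cleavage of the terminal alkene gives the C9 aldehyde under near-neutral conditions that do not epimerise the α-methyl centre C10.

Step 14
Reactants: 20 (2R,3R,4S,6S,7R)-7-(3-iodo-2,5-dimethoxyphenyl)-3,4,7-trimethoxy-2,6-dimethylheptanal; 21 ethyl 2-[bis(2,2,2-trifluoroethoxy)phosphoryl]propanoate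
Product: 22 ethyl (2Z,4S,5R,6S,8S,9R)-9-(3-iodo-2,5-dimethoxyphenyl)-5,6,9-trimethoxy-2,4,8-trimethylnon-2-enoate
Conditions: KN(SiMe3)2, 18-crown-6, THF, −78 °C
Reagents that add atoms: none
Why: Still–Gennari olefination; the electron-poor trifluoroethyl phosphonate with a dissociated potassium counter-ion eliminates fast from the kinetic adduct and gives the trisubstituted Z-enoate (8Z), with no epimerisation of C10 at −78 °C.

Step 15
Reactants: 22 ethyl (2Z,4S,5R,6S,8S,9R)-9-(3-iodo-2,5-dimethoxyphenyl)-5,6,9-trimethoxy-2,4,8-trimethylnon-2-enoate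
Product: 23 (2Z,4S,5R,6S,8S,9R)-9-(3-iodo-2,5-dimethoxyphenyl)-5,6,9-trimethoxy-2,4,8-trimethylnon-2-en-1-ol
Conditions: i-Bu2AlH, CH2Cl2, −78 °C
Reagents that add atoms: none
Why: 1,2-Reduction of the enoate by the aluminium hydride gives the allylic alcohol with the Z geometry intact.

Step 16
Reactants: 23 (2Z,4S,5R,6S,8S,9R)-9-(3-iodo-2,5-dimethoxyphenyl)-5,6,9-trimethoxy-2,4,8-trimethylnon-2-en-1-ol
Product: 24 (2Z,4S,5R,6S,8S,9R)-9-(3-iodo-2,5-dimethoxyphenyl)-5,6,9-trimethoxy-2,4,8-trimethylnon-2-enal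
Conditions: MnO2, CH2Cl2, rt
Reagents that add atoms: none
Why: Allylic oxidation on neutral manganese dioxide gives the Z-enal without acid or base that could isomerise it; it is used at once.

Step 17
Reactants: 25 (R)-4-benzyloxazolidin-2-one; 26 methoxyacetyl chloride
Product: 27 (R)-4-benzyl-3-(2-methoxyacetyl)oxazolidin-2-one
Conditions: n-BuLi, THF, −78 °C; then 26
Reagents that add atoms: none
Why: N-Acylation of the lithiated oxazolidinone by the acid chloride.

Step 18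
Reactants: 24 (2Z,4S,5R,6S,8S,9R)-9-(3-iodo-2,5-dimethoxyphenyl)-5,6,9-trimethoxy-2,4,8-trimethylnon-2-enal; 27 (R)-4-benzyl-3-(2-methoxyacetyl)oxazolidin-2-one
Product: 30 (R)-4-benzyl-3-[(2R,3S,4Z,6S,7R,8S,10S,11R)-3-hydroxy-11-(3-iodo-2,5-dimethoxyphenyl)-2,7,8,11-tetramethoxy-4,6,10-trimethylundec-4-enoyl]oxazolidin-2-one, via dibutylboron enolate 28 (not isolated), via dibutylboron aldolate 29 (not isolated)
Conditions: 27, Bu2BOTf, Et3N, CH2Cl2, −78 to 0 °C; 24, −78 °C; then pH 7 buffer, MeOH, H2O2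
Reagents that add atoms: none
Why: Evans syn glycolate aldol; the (Z)-boron enolate adds through a chair transition state on the enolate face left open by the benzyl group of the (R)-auxiliary, which gives the syn methoxy alcohol with C6 and C7 both in the target configuration (descriptors 2R,3S in the adduct) and 1,2-addition to the enal.

Step 19
Reactants: 30 the aldol adduct
Product: 31 (R)-4-benzyl-3-[(2R,3S,4Z,6S,7R,8S,10S,11R)-3-[(tert-butyldimethylsilyl)oxy]-11-(3-iodo-2,5-dimethoxyphenyl)-2,7,8,11-tetramethoxy-4,6,10-trimethylundec-4-enoyl]oxazolidin-2-one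
Conditions: TBSOTf, 2,6-lutidine, CH2Cl2, −78 to 0 °C
Reagents that add atoms: tert-butyldimethylsilyl trifluoromethanesulfonate, CC(C)(C)[Si](C)(C)OS(=O)(=O)C(F)(F)F
Why: Silylation of the hindered allylic C7 hydroxyl with the silyl triflate blocks retro-aldol and masks the only hydroxyl before the copper step.

Step 20
Reactants: 31 the silylated imide
Product: 32 (2S,3S,4Z,6S,7R,8S,10S,11R)-3-[(tert-butyldimethylsilyl)oxy]-11-(3-iodo-2,5-dimethoxyphenyl)-2,7,8,11-tetramethoxy-4,6,10-trimethylundec-4-en-1-ol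
Conditions: LiBH4, MeOH (1 equiv), THF, 0 °C
Reagents that add atoms: none
Why: Reductive cleavage of the N-acyl oxazolidinone by borohydride gives the primary alcohol (C5) and returns the auxiliary.

Step 21
Reactants: 32 the C5 alcohol
Product: 33 (2R,3S,4Z,6S,7R,8S,10S,11R)-3-[(tert-butyldimethylsilyl)oxy]-11-(3-iodo-2,5-dimethoxyphenyl)-2,7,8,11-tetramethoxy-4,6,10-trimethylundec-4-enal
Conditions: Dess–Martin periodinane, pyridine, CH2Cl2, 0 °C to rt
Reagents that add atoms: none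
Why: Dess–Martin oxidation gives the α-methoxy aldehyde under buffered conditions that do not epimerise C6; it is used directly.

Step 22
Reactants: 33 the C5 aldehyde; 34 methyl 2-[bis(2,2,2-trifluoroethoxy)phosphoryl]acetate
Product: 35 methyl (2Z,4S,5S,6Z,8S,9R,10S,12S,13R)-5-[(tert-butyldimethylsilyl)oxy]-13-(3-iodo-2,5-dimethoxyphenyl)-4,9,10,13-tetramethoxy-6,8,12-trimethyltrideca-2,6-dienoate
Conditions: KN(SiMe3)2, 18-crown-6, THF, −78 °C
Reagents that add atoms: none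
Why: Still–Gennari olefination of an α-alkoxy aldehyde gives the disubstituted Z-enoate (4Z) under kinetic control.

Step 23
Reactants: 35 the Z-enoate
Product: 36 (2Z,4S,5S,6Z,8S,9R,10S,12S,13R)-5-[(tert-butyldimethylsilyl)oxy]-13-(3-iodo-2,5-dimethoxyphenyl)-4,9,10,13-tetramethoxy-6,8,12-trimethyltrideca-2,6-dien-1-ol
Conditions: i-Bu2AlH, CH2Cl2, −78 °C
Reagents that add atoms: none
Why: 1,2-Reduction of the enoate to the Z-allylic alcohol.

Step 24
Reactants: 36 the Z-allylic alcohol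
Product: 37 (2Z,4S,5S,6Z,8S,9R,10S,12S,13R)-5-[(tert-butyldimethylsilyl)oxy]-13-(3-iodo-2,5-dimethoxyphenyl)-4,9,10,13-tetramethoxy-6,8,12-trimethyltrideca-2,6-dienal
Conditions: MnO2, CH2Cl2, rt
Reagents that add atoms: none
Why: Neutral allylic oxidation gives the Z-enal, which is filtered and olefinated without storage.

Step 25
Reactants: 37 the Z-enal; 21 ethyl 2-[bis(2,2,2-trifluoroethoxy)phosphoryl]propanoate
Product: 38 ethyl (2Z,4Z,6S,7S,8Z,10S,11R,12S,14S,15R)-7-[(tert-butyldimethylsilyl)oxy]-15-(3-iodo-2,5-dimethoxyphenyl)-6,11,12,15-tetramethoxy-2,8,10,14-tetramethylpentadeca-2,4,8-trienoate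
Conditions: KN(SiMe3)2, 18-crown-6, THF, −78 °C
Reagents that add atoms: none
Why: A second Still–Gennari olefination sets the trisubstituted 2Z alkene and completes the (2Z,4Z)-dienoate at low temperature.

Step 26
Reactants: 38 the (2Z,4Z)-dienoate
Product: 39 (2Z,4Z,6S,7S,8Z,10S,11R,12S,14S,15R)-7-[(tert-butyldimethylsilyl)oxy]-15-(3-iodo-2,5-dimethoxyphenyl)-6,11,12,15-tetramethoxy-2,8,10,14-tetramethylpentadeca-2,4,8-trienoic acid
Conditions: LiOH, THF/MeOH/H2O, rt; then 1 M HCl to pH 4, 0 °C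
Reagents that add atoms: lithium hydroxide, [Li+].[OH-]
Why: Ester saponification by hydroxide; silyl and methyl ethers and the alkenes are inert to these conditions.

Step 27
Reactants: 39 the dienoic acid
Product: 41 (2Z,4Z,6S,7S,8Z,10S,11R,12S,14S,15R)-7-[(tert-butyldimethylsilyl)oxy]-15-(3-iodo-2,5-dimethoxyphenyl)-6,11,12,15-tetramethoxy-2,8,10,14-tetramethylpentadeca-2,4,8-trienamide, via isobutyl carbonic mixed anhydride 40 (not isolated)
Conditions: i-BuOCOCl, N-methylmorpholine, THF, −20 °C; then NH3 (0.5 M in dioxane), −20 to 0 °C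
Reagents that add atoms: ammonia, N
Why: Mixed carbonic anhydride amidation; the activated acid exists only for minutes at −20 °C before the small, fast nucleophile ammonia captures it, so the Z,Z-diene has no time to isomerise.

Step 28
Reactants: 41 the open-chain primary dienamide aryl iodide
Product: 42 protected macrolactam: 19-membered anilide (N–C20), 2Z,4Z,8Z, 6S,7S,10S,11R,12S,14S,15R, C7 tert-butyldimethylsilyl ether, hydroquinone dimethyl ether
Conditions: CuI (30 mol%), MeNHCH2CH2NHMe (60 mol%), K2CO3, toluene, 60 °C, slow addition of 41 (final 2 mM)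
Reagents that add atoms: none
Why: K2CO3 deprotonates the copper-bound primary amide to a diamine-ligated monovalent copper amidate, which activates the C20–I bond (oxidative addition to a trivalent copper aryl amidate or an equivalent halogen-transfer path) and releases the anilide by C–N reductive elimination. The closest known reaction type is the Goldberg amidation of aryl halides with diamine ligands, which has been used intramolecularly to close 19-membered ansa lactams of this family. The one ring closes end to end as a macrolactam through the new N–C20 bond (ring atoms N, C1–C16, C21, C20), with the substrate added slowly so that its stationary concentration stays low while the catalyst concentration stays useful. No stereocentre is formed. The step needs chemoselective mono-N-arylation, which is secured because the primary amide is the only N–H or O–H nucleophile present (C7–OH is silylated and no carbamate is yet in place) and the product anilide is shielded by the C21 methoxy group. It also needs the three Z-alkenes to survive, which the aryl iodide secures by allowing turnover near 60 °C with a weak, non-nucleophilic base.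

Step 29
Reactants: 42 protected macrolactam
Product: 43 C7 alcohol of the macrolactam (hydroquinone dimethyl ether)
Conditions: Bu4NF, AcOH, THF, rt
Reagents that add atoms: none
Why: Fluoride-mediated desilylation, buffered with acetic acid so that no free alkoxide is exposed to the dienamide.

Step 30
Reactants: 43 C7 alcohol of the macrolactam
Product: 45 7-O-carbamoyl macrolactam (hydroquinone dimethyl ether), via N-trichloroacetyl carbamate 44 (not isolated)
Conditions: Cl3CC(O)NCO, CH2Cl2, 0 °C; then K2CO3, MeOH, rt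
Reagents that add atoms: trichloroacetyl isocyanate, O=C=NC(=O)C(Cl)(Cl)Cl
Why: Addition of the secondary alcohol to the acyl isocyanate followed by methanolysis of the trichloroacetyl group gives the primary carbamate, the hindered anilide N–H being far less reactive than the hydroxyl.

Step 31
Reactants: 45 7-O-carbamoyl macrolactam (hydroquinone dimethyl ether)
Product: 46 7-O-carbamoyl macrolactam benzoquinone (C18 and C21 carbonyls)
Conditions: (NH4)2Ce(NO3)6, MeCN/H2O, 0 °C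
Reagents that add atoms: water, O
Why: Oxidative demethylation of the para-dimethoxyarene by ceric ammonium nitrate gives the para-quinone, as no further alkoxy group on the ring can divert the oxidation to an ortho-quinone.

Step 32
Reactants: 46 7-O-carbamoyl macrolactam benzoquinone
Product: 47 target hydroquinone CNP0109452.1
Conditions: Na2S2O4, EtOAc/H2O, rt, under argon
Reagents that add atoms: none
Why: Dithionite reduction of the quinone to the hydroquinone, a two-electron two-proton reduction that touches neither the carbamate nor the alkenes.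

**Compound list**

1 | 2-hydroxy-5-methoxybenzaldehyde | O=Cc1cc(OC)ccc1O | starting material
2 | 2-hydroxy-3-iodo-5-methoxybenzaldehyde | O=Cc1cc(OC)cc(I)c1O | intermediate
3 | 3-iodo-2,5-dimethoxybenzaldehyde | O=Cc1cc(OC)cc(I)c1OC | intermediate
4 | (1R,2S)-1-(3-iodo-2,5-dimethoxyphenyl)-2-methylbut-3-en-1-yl diisopinocampheylborinate | C=C[C@H](C)[C@@H](OB([C@H]1C[C@H]2C[C@@H]([C@@H]1C)C2(C)C)[C@H]1C[C@H]2C[C@@H]([C@@H]1C)C2(C)C)c1cc(OC)cc(I)c1OC | intermediate
5 | (1R,2S)-1-(3-iodo-2,5-dimethoxyphenyl)-2-methylbut-3-en-1-ol | C=C[C@H](C)[C@@H](O)c1cc(OC)cc(I)c1OC | intermediate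
6 | 1-iodo-2,5-dimethoxy-3-[(1R,2S)-1-methoxy-2-methylbut-3-en-1-yl]benzene | C=C[C@H](C)[C@@H](OC)c1cc(OC)cc(I)c1OC | intermediate
7 | 9-[(3S,4R)-4-(3-iodo-2,5-dimethoxyphenyl)-4-methoxy-3-methylbutyl]-9-borabicyclo[3.3.1]nonane | B1(CC[C@H](C)[C@@H](OC)c2cc(OC)cc(I)c2OC)C2CCCC1CCC2 | intermediate
8 | (3S,4R)-4-(3-iodo-2,5-dimethoxyphenyl)-4-methoxy-3-methylbutan-1-ol | OCC[C@H](C)[C@@H](OC)c1cc(OC)cc(I)c1OC | intermediate
9 | (3S,4R)-4-(3-iodo-2,5-dimethoxyphenyl)-4-methoxy-3-methylbutanal | O=CC[C@H](C)[C@@H](OC)c1cc(OC)cc(I)c1OC | intermediate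
10 | (4R,6S,7R)-7-(3-iodo-2,5-dimethoxyphenyl)-7-methoxy-6-methylhept-1-en-4-yl diisopinocampheylborinate | C=CC[C@@H](OB([C@H]1C[C@H]2C[C@@H]([C@@H]1C)C2(C)C)[C@H]1C[C@H]2C[C@@H]([C@@H]1C)C2(C)C)C[C@H](C)[C@@H](OC)c1cc(OC)cc(I)c1OC | intermediate
11 | (4R,6S,7R)-7-(3-iodo-2,5-dimethoxyphenyl)-7-methoxy-6-methylhept-1-en-4-ol | C=CC[C@@H](O)C[C@H](C)[C@@H](OC)c1cc(OC)cc(I)c1OC | intermediate
12 | 1-[(1R,2S,4R)-1,4-dimethoxy-2-methylhept-6-en-1-yl]-3-iodo-2,5-dimethoxybenzene | C=CC[C@@H](OC)C[C@H](C)[C@@H](OC)c1cc(OC)cc(I)c1OC | intermediate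
13 | 1-[(1R,2S,4S,5E)-1,4-dimethoxy-2-methylhept-5-en-1-yl]-3-iodo-2,5-dimethoxybenzene | C/C=C/[C@@H](OC)C[C@H](C)[C@@H](OC)c1cc(OC)cc(I)c1OC | intermediate
14 | (4S,6S,7R)-7-(3-iodo-2,5-dimethoxyphenyl)-4,7-dimethoxy-6-methylheptane-2,3-diol (mixture at C2 and C3) | CC(O)C(O)[C@@H](OC)C[C@H](C)[C@@H](OC)c1cc(OC)cc(I)c1OC | intermediate
15 | (2S,4S,5R)-5-(3-iodo-2,5-dimethoxyphenyl)-2,5-dimethoxy-4-methylpentanal | O=C[C@@H](OC)C[C@H](C)[C@@H](OC)c1cc(OC)cc(I)c1OC | intermediate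
16 | (3S,4R,5S,7S,8R)-8-(3-iodo-2,5-dimethoxyphenyl)-5,8-dimethoxy-3,7-dimethyloct-1-en-4-yl diisopinocampheylborinate | C=C[C@H](C)[C@@H](OB([C@H]1C[C@H]2C[C@@H]([C@@H]1C)C2(C)C)[C@H]1C[C@H]2C[C@@H]([C@@H]1C)C2(C)C)[C@@H](OC)C[C@H](C)[C@@H](OC)c1cc(OC)cc(I)c1OC | intermediate
17 | (3S,4R,5S,7S,8R)-8-(3-iodo-2,5-dimethoxyphenyl)-5,8-dimethoxy-3,7-dimethyloct-1-en-4-ol | C=C[C@H](C)[C@@H](O)[C@@H](OC)C[C@H](C)[C@@H](OC)c1cc(OC)cc(I)c1OC | intermediate
18 | 1-iodo-2,5-dimethoxy-3-[(1R,2S,4S,5R,6S)-1,4,5-trimethoxy-2,6-dimethyloct-7-en-1-yl]benzene | C=C[C@H](C)[C@@H](OC)[C@@H](OC)C[C@H](C)[C@@H](OC)c1cc(OC)cc(I)c1OC | intermediate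
19 | (3S,4R,5S,7S,8R)-8-(3-iodo-2,5-dimethoxyphenyl)-4,5,8-trimethoxy-3,7-dimethyloctane-1,2-diol (mixture at C2) | OCC(O)[C@H](C)[C@@H](OC)[C@@H](OC)C[C@H](C)[C@@H](OC)c1cc(OC)cc(I)c1OC | intermediate
20 | (2R,3R,4S,6S,7R)-7-(3-iodo-2,5-dimethoxyphenyl)-3,4,7-trimethoxy-2,6-dimethylheptanal | O=C[C@H](C)[C@@H](OC)[C@@H](OC)C[C@H](C)[C@@H](OC)c1cc(OC)cc(I)c1OC | intermediate
21 | ethyl 2-[bis(2,2,2-trifluoroethoxy)phosphoryl]propanoate | CCOC(=O)C(C)P(=O)(OCC(F)(F)F)OCC(F)(F)F | starting material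
22 | ethyl (2Z,4S,5R,6S,8S,9R)-9-(3-iodo-2,5-dimethoxyphenyl)-5,6,9-trimethoxy-2,4,8-trimethylnon-2-enoate | CCOC(=O)/C(C)=C\[C@H](C)[C@@H](OC)[C@@H](OC)C[C@H](C)[C@@H](OC)c1cc(OC)cc(I)c1OC | intermediate
23 | (2Z,4S,5R,6S,8S,9R)-9-(3-iodo-2,5-dimethoxyphenyl)-5,6,9-trimethoxy-2,4,8-trimethylnon-2-en-1-ol | OC/C(C)=C\[C@H](C)[C@@H](OC)[C@@H](OC)C[C@H](C)[C@@H](OC)c1cc(OC)cc(I)c1OC | intermediate
24 | (2Z,4S,5R,6S,8S,9R)-9-(3-iodo-2,5-dimethoxyphenyl)-5,6,9-trimethoxy-2,4,8-trimethylnon-2-enal | O=C/C(C)=C\[C@H](C)[C@@H](OC)[C@@H](OC)C[C@H](C)[C@@H](OC)c1cc(OC)cc(I)c1OC | intermediate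
25 | (R)-4-benzyloxazolidin-2-one | O=C1N[C@H](Cc2ccccc2)CO1 | starting material
26 | methoxyacetyl chloride | COCC(Cl)=O | starting material
27 | (R)-4-benzyl-3-(2-methoxyacetyl)oxazolidin-2-one | COCC(=O)N1[C@H](Cc2ccccc2)COC1=O | intermediate
28 | (Z)-dibutylboron enolate of 27 | CO/C=C(\OB(CCCC)CCCC)N1[C@H](Cc2ccccc2)COC1=O | intermediate
29 | O-dibutylboryl derivative of aldol adduct 30 | O=C1OC[C@@H](Cc2ccccc2)N1C(=O)[C@H](OC)[C@@H](OB(CCCC)CCCC)/C(C)=C\[C@H](C)[C@@H](OC)[C@@H](OC)C[C@H](C)[C@@H](OC)c1cc(OC)cc(I)c1OC | intermediate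
30 | (R)-4-benzyl-3-[(2R,3S,4Z,6S,7R,8S,10S,11R)-3-hydroxy-11-(3-iodo-2,5-dimethoxyphenyl)-2,7,8,11-tetramethoxy-4,6,10-trimethylundec-4-enoyl]oxazolidin-2-one | O=C1OC[C@@H](Cc2ccccc2)N1C(=O)[C@H](OC)[C@@H](O)/C(C)=C\[C@H](C)[C@@H](OC)[C@@H](OC)C[C@H](C)[C@@H](OC)c1cc(OC)cc(I)c1OC | intermediate
31 | 3-O-(tert-butyldimethylsilyl) ether of 30 | O=C1OC[C@@H](Cc2ccccc2)N1C(=O)[C@H](OC)[C@@H](O[Si](C)(C)C(C)(C)C)/C(C)=C\[C@H](C)[C@@H](OC)[C@@H](OC)C[C@H](C)[C@@H](OC)c1cc(OC)cc(I)c1OC | intermediate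
32 | (2S,3S,4Z,6S,7R,8S,10S,11R)-3-[(tert-butyldimethylsilyl)oxy]-11-(3-iodo-2,5-dimethoxyphenyl)-2,7,8,11-tetramethoxy-4,6,10-trimethylundec-4-en-1-ol | OC[C@H](OC)[C@@H](O[Si](C)(C)C(C)(C)C)/C(C)=C\[C@H](C)[C@@H](OC)[C@@H](OC)C[C@H](C)[C@@H](OC)c1cc(OC)cc(I)c1OC | intermediate
33 | (2R,3S,4Z,6S,7R,8S,10S,11R)-3-[(tert-butyldimethylsilyl)oxy]-11-(3-iodo-2,5-dimethoxyphenyl)-2,7,8,11-tetramethoxy-4,6,10-trimethylundec-4-enal | O=C[C@H](OC)[C@@H](O[Si](C)(C)C(C)(C)C)/C(C)=C\[C@H](C)[C@@H](OC)[C@@H](OC)C[C@H](C)[C@@H](OC)c1cc(OC)cc(I)c1OC | intermediate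
34 | methyl 2-[bis(2,2,2-trifluoroethoxy)phosphoryl]acetate | COC(=O)CP(=O)(OCC(F)(F)F)OCC(F)(F)F | starting material
35 | methyl (2Z,4S,5S,6Z,8S,9R,10S,12S,13R)-5-[(tert-butyldimethylsilyl)oxy]-13-(3-iodo-2,5-dimethoxyphenyl)-4,9,10,13-tetramethoxy-6,8,12-trimethyltrideca-2,6-dienoate | COC(=O)/C=C\[C@H](OC)[C@@H](O[Si](C)(C)C(C)(C)C)/C(C)=C\[C@H](C)[C@@H](OC)[C@@H](OC)C[C@H](C)[C@@H](OC)c1cc(OC)cc(I)c1OC | intermediate
36 | (2Z,4S,5S,6Z,8S,9R,10S,12S,13R)-5-[(tert-butyldimethylsilyl)oxy]-13-(3-iodo-2,5-dimethoxyphenyl)-4,9,10,13-tetramethoxy-6,8,12-trimethyltrideca-2,6-dien-1-ol | OC/C=C\[C@H](OC)[C@@H](O[Si](C)(C)C(C)(C)C)/C(C)=C\[C@H](C)[C@@H](OC)[C@@H](OC)C[C@H](C)[C@@H](OC)c1cc(OC)cc(I)c1OC | intermediate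
37 | (2Z,4S,5S,6Z,8S,9R,10S,12S,13R)-5-[(tert-butyldimethylsilyl)oxy]-13-(3-iodo-2,5-dimethoxyphenyl)-4,9,10,13-tetramethoxy-6,8,12-trimethyltrideca-2,6-dienal | O=C/C=C\[C@H](OC)[C@@H](O[Si](C)(C)C(C)(C)C)/C(C)=C\[C@H](C)[C@@H](OC)[C@@H](OC)C[C@H](C)[C@@H](OC)c1cc(OC)cc(I)c1OC | intermediate
38 | ethyl (2Z,4Z,6S,7S,8Z,10S,11R,12S,14S,15R)-7-[(tert-butyldimethylsilyl)oxy]-15-(3-iodo-2,5-dimethoxyphenyl)-6,11,12,15-tetramethoxy-2,8,10,14-tetramethylpentadeca-2,4,8-trienoate | CCOC(=O)/C(C)=C\C=C/[C@H](OC)[C@@H](O[Si](C)(C)C(C)(C)C)/C(C)=C\[C@H](C)[C@@H](OC)[C@@H](OC)C[C@H](C)[C@@H](OC)c1cc(OC)cc(I)c1OC | intermediate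
39 | (2Z,4Z,6S,7S,8Z,10S,11R,12S,14S,15R)-7-[(tert-butyldimethylsilyl)oxy]-15-(3-iodo-2,5-dimethoxyphenyl)-6,11,12,15-tetramethoxy-2,8,10,14-tetramethylpentadeca-2,4,8-trienoic acid | OC(=O)/C(C)=C\C=C/[C@H](OC)[C@@H](O[Si](C)(C)C(C)(C)C)/C(C)=C\[C@H](C)[C@@H](OC)[C@@H](OC)C[C@H](C)[C@@H](OC)c1cc(OC)cc(I)c1OC | intermediate
40 | isobutyl carbonic mixed anhydride of 39 | CC(C)COC(=O)OC(=O)/C(C)=C\C=C/[C@H](OC)[C@@H](O[Si](C)(C)C(C)(C)C)/C(C)=C\[C@H](C)[C@@H](OC)[C@@H](OC)C[C@H](C)[C@@H](OC)c1cc(OC)cc(I)c1OC | intermediate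
41 | (2Z,4Z,6S,7S,8Z,10S,11R,12S,14S,15R)-7-[(tert-butyldimethylsilyl)oxy]-15-(3-iodo-2,5-dimethoxyphenyl)-6,11,12,15-tetramethoxy-2,8,10,14-tetramethylpentadeca-2,4,8-trienamide | NC(=O)/C(C)=C\C=C/[C@H](OC)[C@@H](O[Si](C)(C)C(C)(C)C)/C(C)=C\[C@H](C)[C@@H](OC)[C@@H](OC)C[C@H](C)[C@@H](OC)c1cc(OC)cc(I)c1OC | intermediate
42 | protected macrolactam: 19-membered N–C20 anilide, 2Z,4Z,8Z, 6S,7S,10S,11R,12S,14S,15R, C7 tert-butyldimethylsilyl ether, C18 and C21 methyl ethers | CO[C@H]1[C@@H](OC)C[C@H](C)[C@@H](OC)c2cc(OC)cc(c2OC)NC(=O)/C(C)=C\C=C/[C@H](OC)[C@@H](O[Si](C)(C)C(C)(C)C)/C(C)=C\[C@@H]1C | intermediate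
43 | C7 alcohol of the macrolactam (C18 and C21 methyl ethers) | CO[C@H]1[C@@H](OC)C[C@H](C)[C@@H](OC)c2cc(OC)cc(c2OC)NC(=O)/C(C)=C\C=C/[C@H](OC)[C@@H](O)/C(C)=C\[C@@H]1C | intermediate
44 | C7 N-(trichloroacetyl)carbamate of the macrolactam | CO[C@H]1[C@@H](OC)C[C@H](C)[C@@H](OC)c2cc(OC)cc(c2OC)NC(=O)/C(C)=C\C=C/[C@H](OC)[C@@H](OC(=O)NC(=O)C(Cl)(Cl)Cl)/C(C)=C\[C@@H]1C | intermediate
45 | C7 carbamate of the macrolactam (C18 and C21 methyl ethers) | CO[C@H]1[C@@H](OC)C[C@H](C)[C@@H](OC)c2cc(OC)cc(c2OC)NC(=O)/C(C)=C\C=C/[C@H](OC)[C@@H](OC(N)=O)/C(C)=C\[C@@H]1C | intermediate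
46 | C7 carbamate macrolactam para-benzoquinone | CO[C@H]1[C@@H](OC)C[C@H](C)[C@@H](OC)C2=CC(=O)C=C(C2=O)NC(=O)/C(C)=C\C=C/[C@H](OC)[C@@H](OC(N)=O)/C(C)=C\[C@@H]1C | intermediate
47 | CNP0109452.1, the C18,C21-hydroquinone (2Z,4Z,8Z; 6S,7S,10S,11R,12S,14S,15R) | CO[C@H]1[C@@H](OC)C[C@H](C)[C@@H](OC)c2cc(O)cc(c2O)NC(=O)/C(C)=C\C=C/[C@H](OC)[C@@H](OC(N)=O)/C(C)=C\[C@@H]1C | target

**Step count.** Total: 32 steps. Longest linear sequence: 31 steps (steps 1–16 and 18–32); step 17 prepares the acylated auxiliary.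

**Steps most likely to fail**

Step 28. Intermolecular N-arylation may outrun ring closure and give oligomers, and if the temperature has to be raised the dienamide may drift from Z to E. The fallback reverses the order of bond formation at nitrogen and sets out from acid 39. Copper-catalysed amination of the aryl iodide with aqueous ammonia at room temperature (CuI, L-proline, K2CO3, DMSO) should give (2Z,4Z,6S,7S,8Z,10S,11R,12S,14S,15R)-15-(3-amino-2,5-dimethoxyphenyl)-7-[(tert-butyldimethylsilyl)oxy]-6,11,12,15-tetramethoxy-2,8,10,14-tetramethylpentadeca-2,4,8-trienoic acid F1. Macrolactamisation by acylation of the aniline (BOP-Cl, i-Pr2NEt, toluene, high dilution) then forms the N–C1 bond, and the route is rejoined at macrolactam 42.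

Step 9. The double bond may migrate further into the enol ether, or migration may stall and leave inseparable mixtures. The fallback avoids the allyl group and sets out from aldehyde 9. Reagent-controlled addition of (E)-hex-1-enylzinc (1-hexyne, (c-C6H11)2BH, then Et2Zn, with catalytic (+)-3-exo-morpholinoisoborneol, the ligand antipode that directs re-face transfer) should give (1R,2S,4S,5E)-1-(3-iodo-2,5-dimethoxyphenyl)-1-methoxy-2-methyldec-5-en-4-ol F2, with the alkene already next to the carbinol. Methylation (NaH, MeI) gives 1-[(1R,2S,4S,5E)-1,4-dimethoxy-2-methyldec-5-en-1-yl]-3-iodo-2,5-dimethoxybenzene F3. Cleavage with OsO4 and NaIO4 rejoins the route at aldehyde 15.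

Step 11. The α-methoxy aldehyde may epimerise or hydrate before it reacts, and the crotylborane may scramble its geometry if the temperature rises, both eroding the C10–C12 diastereomer ratio. The fallback replaces crotylboration by an auxiliary-controlled aldol and sets out from aldehyde 15. The dibutylboron enolate of (R)-4-benzyl-3-propionyloxazolidin-2-one (Bu2BOTf, i-Pr2NEt) should give the syn adduct (R)-4-benzyl-3-[(2R,3R,4S,6S,7R)-3-hydroxy-7-(3-iodo-2,5-dimethoxyphenyl)-4,7-dimethoxy-2,6-dimethylheptanoyl]oxazolidin-2-one F4. Methylation with Me3OBF4 and 1,8-bis(dimethylamino)naphthalene gives (R)-4-benzyl-3-[(2R,3R,4S,6S,7R)-7-(3-iodo-2,5-dimethoxyphenyl)-3,4,7-trimethoxy-2,6-dimethylheptanoyl]oxazolidin-2-one F5. Reduction with LiBH4 gives (2S,3R,4S,6S,7R)-7-(3-iodo-2,5-dimethoxyphenyl)-3,4,7-trimethoxy-2,6-dimethylheptan-1-ol F6, and Dess–Martin oxidation rejoins the route at aldehyde 20.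

Further compounds
F1 | step 28 | (2Z,4Z,6S,7S,8Z,10S,11R,12S,14S,15R)-15-(3-amino-2,5-dimethoxyphenyl)-7-[(tert-butyldimethylsilyl)oxy]-6,11,12,15-tetramethoxy-2,8,10,14-tetramethylpentadeca-2,4,8-trienoic acid | OC(=O)/C(C)=C\C=C/[C@H](OC)[C@@H](O[Si](C)(C)C(C)(C)C)/C(C)=C\[C@H](C)[C@@H](OC)[C@@H](OC)C[C@H](C)[C@@H](OC)c1cc(OC)cc(N)c1OC
F2 | step 9 | (1R,2S,4S,5E)-1-(3-iodo-2,5-dimethoxyphenyl)-1-methoxy-2-methyldec-5-en-4-ol | CCCC/C=C/[C@@H](O)C[C@H](C)[C@@H](OC)c1cc(OC)cc(I)c1OC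
F3 | step 9 | 1-[(1R,2S,4S,5E)-1,4-dimethoxy-2-methyldec-5-en-1-yl]-3-iodo-2,5-dimethoxybenzene | CCCC/C=C/[C@@H](OC)C[C@H](C)[C@@H](OC)c1cc(OC)cc(I)c1OC
F4 | step 11 | (R)-4-benzyl-3-[(2R,3R,4S,6S,7R)-3-hydroxy-7-(3-iodo-2,5-dimethoxyphenyl)-4,7-dimethoxy-2,6-dimethylheptanoyl]oxazolidin-2-one | O=C1OC[C@@H](Cc2ccccc2)N1C(=O)[C@H](C)[C@@H](O)[C@@H](OC)C[C@H](C)[C@@H](OC)c1cc(OC)cc(I)c1OC
F5 | step 11 | (R)-4-benzyl-3-[(2R,3R,4S,6S,7R)-7-(3-iodo-2,5-dimethoxyphenyl)-3,4,7-trimethoxy-2,6-dimethylheptanoyl]oxazolidin-2-one | O=C1OC[C@@H](Cc2ccccc2)N1C(=O)[C@H](C)[C@@H](OC)[C@@H](OC)C[C@H](C)[C@@H](OC)c1cc(OC)cc(I)c1OC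
F6 | step 11 | (2S,3R,4S,6S,7R)-7-(3-iodo-2,5-dimethoxyphenyl)-3,4,7-trimethoxy-2,6-dimethylheptan-1-ol | OC[C@H](C)[C@@H](OC)[C@@H](OC)C[C@H](C)[C@@H](OC)c1cc(OC)cc(I)c1OC
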